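## Retrosynthetic overview

1. Target 26 ⇐ fluoride removal of all silicon groups ⇐ epimerisation at decalin C2 ⇐ intramolecular inverse-demand Diels–Alder reaction of acyclic dienone 23, which closes decalin rings A and B together, as in the presumed biosynthesis.
2. Dienone 23 ⇐ C3-lithiated pyridine 22 + Weinreb tetraenamide 8; (S)-citronellol supplies the C7 methyl stereocentre.
3. Oxirane C2'–O–C3' ⇐ cis-diol ⇐ C2'=C3' alkene of 17; both operations occur on the face opposite to the two cis oxygen atoms at C1' and C4'.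
4. Key disconnection C5–C1': 5-lithio-2,4-dialkoxypyridine 15 + (R)-4-silyloxycyclohex-2-enone 12. Enabling feature: C1' is the fully substituted carbinol carbon of the cyclohexane ring, 1,4-cis to the C4' carbinol and flanked by the C2'–C3' epoxide. With the epoxide taken back to a C2'=C3' alkene, C1' is the carbonyl carbon of a γ-oxygenated cyclohexenone whose single stereocentre C4' steers the nucleophile. C5 of the pyridone ring (ortho to O4, β to N1) is the position that a 5-bromo-2,4-dialkoxypyridine metalates.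
5. Ring order: pyridine and cyclohexene rings are bought; oxirane ring in step 13; decalin rings A and B in step 15.

Key step: step 11

Remark: C1'–C6' denote the cyclohexane ring (C1' quaternary carbinol, C2'/C3' oxirane carbons, C4' secondary carbinol) and decalin locants follow octahydronaphthalene numbering; compounds 1, 4, 9 and 13 are taken as commercial.

## Route

Step 1
Reactants: 1 (S)-citronellol
Product: 2 5-{[(3S)-3,7-dimethyloct-6-en-1-yl]sulfanyl}-1-phenyl-1H-tetrazole
Conditions: 1-phenyl-1H-tetrazole-5-thiol, PPh3, DIAD, THF, 0 °C → rt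
Reagents that add atoms: 1-phenyl-1H-tetrazole-5-thiol, Sc1nnnn1-c1ccccc1
Why: Mitsunobu thioetherification of an unhindered primary alcohol should be clean, and the remote C3 stereocentre is not touched.

Step 2
Reactants: 2 sulfide
Product: 3 5-{[(3S)-3,7-dimethyloct-6-en-1-yl]sulfonyl}-1-phenyl-1H-tetrazole
Conditions: H2O2 (30 %), (NH4)6Mo7O24·4H2O (cat.), EtOH, 0 °C → rt
Reagents that add atoms: hydrogen peroxide, OO
Why: Molybdate-catalysed sulfide-to-sulfone oxidation is selective for sulfur over a trisubstituted alkene.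

Step 3
Reactants: 3 sulfone; 4 (E)-but-2-enal
Product: 5 (2E,4E,7S)-7,11-dimethyldodeca-2,4,10-triene
Conditions: KN(SiMe3)2, DME, −60 °C; then 4, −60 °C → rt
Reagents that add atoms: none
Why: Julia–Kocienski olefination of an alkyl phenyltetrazolyl sulfone with an enal should give the new C4=C5 bond E, while the C2=C3 geometry comes from the enal.

Step 4
Reactants: 5 triene
Product: 6 (2E,6S,8E,10E)-2,6-dimethyldodeca-2,8,10-trien-1-ol
Conditions: SeO2 (cat.), t-BuOOH, salicylic acid (cat.), CH2Cl2, rt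
Reagents that add atoms: tert-butyl hydroperoxide, CC(C)(C)OO (oxygen passed on through SeO2, O=[Se]=O)
Why: Selenium dioxide allylic oxidation (ene reaction, then 2,3-sigmatropic shift) attacks the most electron-rich trisubstituted alkene at its E-methyl group, as in terpenes that also carry a conjugated diene; any over-oxidised 7 is carried into step 5.

Step 5
Reactants: 6 allylic alcohol
Product: 7 (2E,6S,8E,10E)-2,6-dimethyldodeca-2,8,10-trienal
Conditions: MnO2, CH2Cl2, rt
Reagents that add atoms: none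
Why: MnO2 oxidises allylic alcohols selectively and without E/Z isomerisation.

Step 6
Reactants: 7 enal
Product: 8 (2E,4E,8S,10E,12E)-N-methoxy-N,4,8-trimethyltetradeca-2,4,10,12-tetraenamide
Conditions: (EtO)2P(O)CH2C(O)N(OMe)Me, LiCl, DBU, MeCN, rt
Reagents that add atoms: diethyl {2-[methoxy(methyl)amino]-2-oxoethyl}phosphonate, CCOP(=O)(OCC)CC(=O)N(C)OC
Why: Horner–Wadsworth–Emmons olefination under Masamune–Roush conditions should give the E-enamide without disturbing the other alkenes.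

Step 7
Reactants: 9 1,4-dioxaspiro[4.5]dec-6-en-8-one
Product: 10 (8R)-1,4-dioxaspiro[4.5]dec-6-en-8-ol
Conditions: RuCl[(R,R)-TsDPEN](p-cymene) (1 mol %), HCO2Na, n-Bu4NCl, CH2Cl2/H2O, rt
Reagents that add atoms: none
Why: Noyori asymmetric transfer hydrogenation; the alkene takes the place of the aryl group of an aryl ketone in the catalyst pocket, so the (R,R)-catalyst should deliver hydride to give the (R)-allylic alcohol.

Step 8
Reactants: 10 allylic alcohol
Product: 11 tert-butyl{[(8R)-1,4-dioxaspiro[4.5]dec-6-en-8-yl]oxy}dimethylsilane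
Conditions: TBSCl, imidazole, DMF, rt
Reagents that add atoms: tert-butyldimethylsilyl chloride, CC(C)(C)[Si](C)(C)Cl
Why: Standard silylation of a secondary alcohol, with no change at the stereocentre.

Step 9
Reactants: 11 silyl ether
Product: 12 (4R)-4-[(tert-butyldimethylsilyl)oxy]cyclohex-2-en-1-one
Conditions: PPTS, acetone/H2O, 55 °C
Reagents that add atoms: water, O
Why: Mild acid-catalysed ketal hydrolysis should free the enone while the TBS ether survives.

Step 10
Reactants: 13 5-bromo-2,4-dichloropyridine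
Product: 14 5-bromo-2,4-bis[2-(trimethylsilyl)ethoxy]pyridine
Conditions: NaH, Me3SiCH2CH2OH (2.5 equiv), DMF, 0 → 70 °C
Reagents that add atoms: 2-(trimethylsilyl)ethanol, C[Si](C)(C)CCO
Why: Nucleophilic aromatic substitution occurs first at the 4-chloride and then at the 2-chloride (both activated by the ring nitrogen), while the 5-bromide, β to nitrogen, is inert.

Step 11
Reactants: 14 5-bromo-2,4-bis[2-(trimethylsilyl)ethoxy]pyridine; 12 (4R)-4-[(tert-butyldimethylsilyl)oxy]cyclohex-2-en-1-one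
Product: 17 5-{(1S,4R)-4-[(tert-butyldimethylsilyl)oxy]-1-[(triethylsilyl)oxy]cyclohex-2-en-1-yl}-2,4-bis[2-(trimethylsilyl)ethoxy]pyridine, via 5-lithiopyridine 15 (not isolated), via lithium alkoxide 16 (not isolated)
Conditions: n-BuLi, THF, −78 °C; 12, −78 °C; then TESOTf, 2,6-lutidine, −78 → 0 °C
Reagents that add atoms: triethylsilyl trifluoromethanesulfonate, CC[Si](CC)(CC)OS(=O)(=O)C(F)(F)F
Why: Bromine–lithium exchange at C5 gives aryllithium 15, which adds 1,2 to the carbonyl carbon of 12 (the future C1'), and the tertiary lithium alkoxide 16 is silylated in the same flask. The closest known reaction types are the addition of 5-lithio-2,4-dialkoxypyridines to cyclohexanones and the 1,2-addition of organolithium reagents to γ-silyloxy cyclohexenones. No ring is closed; the step forms the only bond between the two ring systems and with it the full carbon skeleton of the eastern half. The new quaternary stereocentre C1' is controlled by C4': the silyloxy group prefers the pseudoaxial position of the enone half-chair and the aryllithium enters axially on the opposite face, so the aryl group ends trans to OTBS and the two oxygen atoms end cis (1S,4R). The step needs 1,2- over 1,4-addition and over enolisation, which a hard aryllithium at −78 °C secures, and anti over syn attack, which the bulky γ-silyloxy group secures. The cis-1,4-dioxygen pattern it sets is what later forces the diol, and so the oxirane, onto the opposite face.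

Step 12
Reactants: 17 bis-silyl ether
Product: 18 (1'R,2'S,3'R,4'R)-cis-2',3'-diol of 17, i.e. 4-[(tert-butyldimethylsilyl)oxy]-1-{4,6-bis[2-(trimethylsilyl)ethoxy]pyridin-3-yl}-1-[(triethylsilyl)oxy]cyclohexane-2,3-diol, both hydroxyl groups trans to the two silyloxy groups
Conditions: OsO4 (5 mol %), NMO, acetone/H2O, rt
Reagents that add atoms: N-methylmorpholine N-oxide, C[N+]1([O-])CCOCC1; water, O; OsO4 as catalytic carrier, O=[Os](=O)(=O)=O
Why: Upjohn dihydroxylation; osmylation of cyclic allylic ethers occurs anti to the allylic oxygen, and here both allylic oxygen atoms lie on one face, so C2' and C3' are set on the other, and unlike a peracid the reagent does not oxidise the pyridine nitrogen.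

Step 13
Reactants: 18 diol
Product: 21 5-{(1S,2R,5R,6R)-5-[(tert-butyldimethylsilyl)oxy]-2-[(triethylsilyl)oxy]-7-oxabicyclo[4.1.0]heptan-2-yl}-2,4-bis[2-(trimethylsilyl)ethoxy]pyridine, via cyclic orthoacetate 19 (not isolated), via chloro acetate 20 (not isolated)
Conditions: MeC(OMe)3, PPTS (cat.), CH2Cl2, rt; Me3SiCl, CH2Cl2, rt; K2CO3, MeOH, rt
Reagents that add atoms: none
Why: One-pot cis-diol-to-epoxide conversion: the acetoxonium ion from 19 is opened by chloride at the less hindered C3' with inversion, and methanolysis of the acetate then closes the oxirane by a second inversion at C3', so the oxirane lies on the face of the former diol, trans to both silyloxy groups.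

Step 14
Reactants: 21 epoxide; 8 Weinreb tetraenamide
Product: 23 (2E,4E,8S,10E,12E)-1-(5-{(1S,2R,5R,6R)-5-[(tert-butyldimethylsilyl)oxy]-2-[(triethylsilyl)oxy]-7-oxabicyclo[4.1.0]heptan-2-yl}-2,4-bis[2-(trimethylsilyl)ethoxy]pyridin-3-yl)-4,8-dimethyltetradeca-2,4,10,12-tetraen-1-one, via 3-lithiopyridine 22 (not isolated)
Conditions: n-BuLi, THF, −78 → −40 °C; 8, −78 → 0 °C; H2O
Reagents that add atoms: none
Why: Directed ortho-lithiation at C3, the position between the two alkoxy groups, followed by Weinreb ketone synthesis, in which the chelated tetrahedral intermediate prevents over-addition; the hindered oxirane should be inert at low temperature.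

Step 15
Reactants: 23 dienone
Product: 24 (1R,2R,4aS,7S,8aR)-4,7-dimethyl-1-[(E)-prop-1-enyl]-1,2,4a,5,6,7,8,8a-octahydronaphthalen-2-yl ketone of the protected pyridine (C2 epimer of 25)
Conditions: toluene (0.01 M), BHT, 110 °C, sealed tube
Reagents that add atoms: none
Why: Intramolecular inverse-electron-demand Diels–Alder reaction (4π: C2=C3–C4=C4a of the dienone; 2π: C8a=C1 of the terminal diene), copying the presumed biosynthesis; a trans-fused chair-like transition state with the C7 methyl equatorial sets C4a and C8a, the E-dienophile sets C1, and the E-enone places the acyl group cis to C5, i.e. axial at C2.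

Step 16
Reactants: 24 C2-epimeric ketone
Product: 25 (1R,2S,4aS,7S,8aR)-4,7-dimethyl-1-[(E)-prop-1-enyl]-1,2,4a,5,6,7,8,8a-octahydronaphthalen-2-yl ketone of the protected pyridine
Conditions: K2CO3, MeOH/THF, rt
Reagents that add atoms: none
Why: Base-mediated epimerisation through the dienolate; α-protonation returns the β,γ-unsaturated ketone and the equilibrium should favour the all-equatorial C2 configuration of the target.

Step 17
Reactants: 25 protected ketone
Product: 26 4-hydroxy-5-[(1S,2R,5R,6S)-2,5-dihydroxy-7-oxabicyclo[4.1.0]heptan-2-yl]-3-{[(1R,2S,4aS,7S,8aR)-4,7-dimethyl-1-[(E)-prop-1-enyl]-1,2,4a,5,6,7,8,8a-octahydronaphthalen-2-yl]carbonyl}pyridin-2(1H)-one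
Conditions: n-Bu4NF, AcOH (1:1), THF, 0 °C → rt
Reagents that add atoms: none
Why: Fluoride-induced global desilylation: the two 2-(trimethylsilyl)ethyl ethers fragment with loss of ethene to free the 4-hydroxy-2-pyridone, the TES and TBS ethers are cleaved, and the acetic acid buffer suppresses alkoxide-driven epoxide migration.

## Compound list

1 | (S)-citronellol, (3S)-3,7-dimethyloct-6-en-1-ol | OCC[C@@H](C)CCC=C(C)C | starting material
2 | 5-{[(3S)-3,7-dimethyloct-6-en-1-yl]sulfanyl}-1-phenyl-1H-tetrazole | c1ccccc1-n1nnnc1SCC[C@@H](C)CCC=C(C)C | intermediate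
3 | 5-{[(3S)-3,7-dimethyloct-6-en-1-yl]sulfonyl}-1-phenyl-1H-tetrazole | c1ccccc1-n1nnnc1S(=O)(=O)CC[C@@H](C)CCC=C(C)C | intermediate
4 | (E)-but-2-enal | C/C=C/C=O | starting material
5 | (2E,4E,7S)-7,11-dimethyldodeca-2,4,10-triene | C/C=C/C=C/C[C@@H](C)CCC=C(C)C | intermediate
6 | (2E,6S,8E,10E)-2,6-dimethyldodeca-2,8,10-trien-1-ol | C/C=C/C=C/C[C@@H](C)CC/C=C(C)/CO | intermediate
7 | (2E,6S,8E,10E)-2,6-dimethyldodeca-2,8,10-trienal | C/C=C/C=C/C[C@@H](C)CC/C=C(C)/C=O | intermediate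
8 | (2E,4E,8S,10E,12E)-N-methoxy-N,4,8-trimethyltetradeca-2,4,10,12-tetraenamide | C/C=C/C=C/C[C@@H](C)CC/C=C(C)/C=C/C(=O)N(C)OC | intermediate
9 | 1,4-dioxaspiro[4.5]dec-6-en-8-one | O=C1C=CC2(CC1)OCCO2 | starting material
10 | (8R)-1,4-dioxaspiro[4.5]dec-6-en-8-ol | O[C@H]1C=CC2(CC1)OCCO2 | intermediate
11 | tert-butyl{[(8R)-1,4-dioxaspiro[4.5]dec-6-en-8-yl]oxy}dimethylsilane | CC(C)(C)[Si](C)(C)O[C@H]1C=CC2(CC1)OCCO2 | intermediate
12 | (4R)-4-[(tert-butyldimethylsilyl)oxy]cyclohex-2-en-1-one | O=C1C=C[C@H](O[Si](C)(C)C(C)(C)C)CC1 | intermediate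
13 | 5-bromo-2,4-dichloropyridine | Clc1cc(Cl)c(Br)cn1 | starting material
14 | 5-bromo-2,4-bis[2-(trimethylsilyl)ethoxy]pyridine | C[Si](C)(C)CCOc1cc(OCC[Si](C)(C)C)c(Br)cn1 | intermediate
15 | {4,6-bis[2-(trimethylsilyl)ethoxy]pyridin-3-yl}lithium | C[Si](C)(C)CCOc1cc(OCC[Si](C)(C)C)c([Li])cn1 | intermediate
16 | lithium (1S,4R)-4-[(tert-butyldimethylsilyl)oxy]-1-{4,6-bis[2-(trimethylsilyl)ethoxy]pyridin-3-yl}cyclohex-2-en-1-olate | C[Si](C)(C)CCOc1cc(OCC[Si](C)(C)C)c(cn1)[C@]1(O[Li])CC[C@@H](O[Si](C)(C)C(C)(C)C)C=C1 | intermediate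
17 | 5-{(1S,4R)-4-[(tert-butyldimethylsilyl)oxy]-1-[(triethylsilyl)oxy]cyclohex-2-en-1-yl}-2,4-bis[2-(trimethylsilyl)ethoxy]pyridine | C[Si](C)(C)CCOc1cc(OCC[Si](C)(C)C)c(cn1)[C@]1(O[Si](CC)(CC)CC)CC[C@@H](O[Si](C)(C)C(C)(C)C)C=C1 | intermediate
18 | (1'R,2'S,3'R,4'R)-cis-2',3'-diol of 17 (hydroxyls trans to both silyloxy groups) | C[Si](C)(C)CCOc1cc(OCC[Si](C)(C)C)c(cn1)[C@]1(O[Si](CC)(CC)CC)CC[C@@H](O[Si](C)(C)C(C)(C)C)[C@H](O)[C@@H]1O | intermediate
19 | 2',3'-O-(1-methoxyethylidene) cyclic orthoacetate of 18 (orthoester carbon as a mixture) | C[Si](C)(C)CCOc1cc(OCC[Si](C)(C)C)c(cn1)[C@]1(O[Si](CC)(CC)CC)CC[C@@H](O[Si](C)(C)C(C)(C)C)[C@@H]2OC(C)(OC)O[C@H]12 | intermediate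
20 | trans-3'-chloro-2'-acetate (chlorine on the face of the silyloxy groups, acetoxy on the opposite face) | C[Si](C)(C)CCOc1cc(OCC[Si](C)(C)C)c(cn1)[C@]1(O[Si](CC)(CC)CC)CC[C@@H](O[Si](C)(C)C(C)(C)C)[C@@H](Cl)[C@@H]1OC(C)=O | intermediate
21 | 5-{(1S,2R,5R,6R)-5-[(tert-butyldimethylsilyl)oxy]-2-[(triethylsilyl)oxy]-7-oxabicyclo[4.1.0]heptan-2-yl}-2,4-bis[2-(trimethylsilyl)ethoxy]pyridine | C[Si](C)(C)CCOc1cc(OCC[Si](C)(C)C)c(cn1)[C@]1(O[Si](CC)(CC)CC)CC[C@@H](O[Si](C)(C)C(C)(C)C)[C@@H]2O[C@@H]21 | intermediate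
22 | 3-lithio derivative of 21 | C[Si](C)(C)CCOc1c([Li])c(OCC[Si](C)(C)C)c(cn1)[C@]1(O[Si](CC)(CC)CC)CC[C@@H](O[Si](C)(C)C(C)(C)C)[C@@H]2O[C@@H]21 | intermediate
23 | (2E,4E,8S,10E,12E)-1-(5-{(1S,2R,5R,6R)-5-[(tert-butyldimethylsilyl)oxy]-2-[(triethylsilyl)oxy]-7-oxabicyclo[4.1.0]heptan-2-yl}-2,4-bis[2-(trimethylsilyl)ethoxy]pyridin-3-yl)-4,8-dimethyltetradeca-2,4,10,12-tetraen-1-one | C/C=C/C=C/C[C@@H](C)CC/C=C(C)/C=C/C(=O)c1c(OCC[Si](C)(C)C)c(cnc1OCC[Si](C)(C)C)[C@]1(O[Si](CC)(CC)CC)CC[C@@H](O[Si](C)(C)C(C)(C)C)[C@@H]2O[C@@H]21 | intermediate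
24 | protected (1R,2R,4aS,7S,8aR)-decalinyl ketone (C2 epimer, acyl axial) | C/C=C/[C@@H]1[C@H]2C[C@@H](C)CC[C@@H]2C(C)=C[C@@H]1C(=O)c1c(OCC[Si](C)(C)C)c(cnc1OCC[Si](C)(C)C)[C@]1(O[Si](CC)(CC)CC)CC[C@@H](O[Si](C)(C)C(C)(C)C)[C@@H]2O[C@@H]21 | intermediate
25 | protected (1R,2S,4aS,7S,8aR)-decalinyl ketone (all-equatorial) | C/C=C/[C@@H]1[C@H]2C[C@@H](C)CC[C@@H]2C(C)=C[C@H]1C(=O)c1c(OCC[Si](C)(C)C)c(cnc1OCC[Si](C)(C)C)[C@]1(O[Si](CC)(CC)CC)CC[C@@H](O[Si](C)(C)C(C)(C)C)[C@@H]2O[C@@H]21 | intermediate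
26 | 4-hydroxy-5-[(1S,2R,5R,6S)-2,5-dihydroxy-7-oxabicyclo[4.1.0]heptan-2-yl]-3-{[(1R,2S,4aS,7S,8aR)-4,7-dimethyl-1-[(E)-prop-1-enyl]-1,2,4a,5,6,7,8,8a-octahydronaphthalen-2-yl]carbonyl}pyridin-2(1H)-one | C/C=C/[C@@H]1[C@H]2C[C@@H](C)CC[C@@H]2C(C)=C[C@H]1C(=O)c1c(O)c([C@]2(O)CC[C@@H](O)[C@@H]3O[C@@H]32)c[nH]c1=O | target

## Step count and risks

Total step count: 17. Longest linear sequence: 10 steps (steps 7–9 and 11–17).

Three steps most likely to fail:

**Step 11 (key step).** What may go wrong is poor facial selectivity (attack of 15 on the face that carries the silyloxy group) or enolisation of 12 by the aryllithium. The fallback replaces steric control by alkoxide-directed delivery in the enantiomeric series and then inverts C4'; it sets out from 9 and 14 and comes back at 17. Transfer hydrogenation of 9 with RuCl[(S,S)-TsDPEN](p-cymene) gives (8S)-1,4-dioxaspiro[4.5]dec-6-en-8-ol F1, and hydrolysis (PPTS, acetone/H2O) gives (4S)-4-hydroxycyclohex-2-en-1-one F2. The magnesium alkoxide of F2 (i-PrMgCl, THF, −78 °C) is treated with the aryl Grignard reagent made from 15 and MgBr2·OEt2, so that the aryl group is passed to the carbonyl on the alkoxide face, giving (1S,4S)-1-{4,6-bis[2-(trimethylsilyl)ethoxy]pyridin-3-yl}cyclohex-2-ene-1,4-diol F3. Mitsunobu inversion of the secondary allylic hydroxyl (4-nitrobenzoic acid, PPh3, DIAD) gives (1R,4S)-4-hydroxy-4-{4,6-bis[2-(trimethylsilyl)ethoxy]pyridin-3-yl}cyclohex-2-en-1-yl 4-nitrobenzoate F4. Methanolysis (K2CO3, MeOH) gives the (1S,4R)-cis-diol F5, TBSCl/imidazole silylates only the secondary hydroxyl to give (1S,4R)-4-[(tert-butyldimethylsilyl)oxy]-1-{4,6-bis[2-(trimethylsilyl)ethoxy]pyridin-3-yl}cyclohex-2-en-1-ol F6, and TESOTf/2,6-lutidine returns to 17.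

**Step 15.** What may go wrong is loss of periselectivity (normal-demand addition of the terminal diene to the γ,δ-double bond of the dienone) or cis ring fusion, on material that already carries the whole eastern half. The fallback closes the decalin on a small aldehyde first and attaches it afterwards; it sets out from 7 and 21 and comes back at 25. Wittig homologation of 7 with Ph3P=CHCHO (toluene, 80 °C) gives (2E,4E,8S,10E,12E)-4,8-dimethyltetradeca-2,4,10,12-tetraenal F7. The Me2AlCl-promoted intramolecular Diels–Alder reaction (CH2Cl2, −78 °C → rt) gives (1R,2R,4aS,7S,8aR)-4,7-dimethyl-1-[(E)-prop-1-enyl]-1,2,4a,5,6,7,8,8a-octahydronaphthalene-2-carbaldehyde F8, which can be purified and is equilibrated with DBU to the all-equatorial (1R,2S,4aS,7S,8aR)-aldehyde F9. Addition of 22 (made from 21 with n-BuLi as in step 14) to F9 gives the secondary carbinol F10 (mixture at the new carbinol carbon), and Dess–Martin oxidation returns to 25.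

**Step 12.** What may go wrong is very slow osmylation of an alkene flanked by a quaternary and a silyloxy-bearing carbon, or erosion of facial selectivity by the bulky aryl group. The fallback epoxidises directly with a peracid, accepts oxidation of the pyridine nitrogen and removes that oxygen afterwards; it sets out from 17 and comes back at 21, bypassing 18–20. Excess mCPBA (NaHCO3, CH2Cl2, rt) should epoxidise the alkene anti to both silyloxy groups and give 5-{(1S,2R,5R,6R)-5-[(tert-butyldimethylsilyl)oxy]-2-[(triethylsilyl)oxy]-7-oxabicyclo[4.1.0]heptan-2-yl}-2,4-bis[2-(trimethylsilyl)ethoxy]pyridine 1-oxide F11; bis(pinacolato)diboron (MeCN, 60 °C) then deoxygenates the N-oxide to 21.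

Further compounds
F1 | step 11 | (8S)-1,4-dioxaspiro[4.5]dec-6-en-8-ol | O[C@@H]1C=CC2(CC1)OCCO2
F2 | step 11 | (4S)-4-hydroxycyclohex-2-en-1-one | O=C1C=C[C@@H](O)CC1
F3 | step 11 | (1S,4S)-1-{4,6-bis[2-(trimethylsilyl)ethoxy]pyridin-3-yl}cyclohex-2-ene-1,4-diol | C[Si](C)(C)CCOc1cc(OCC[Si](C)(C)C)c(cn1)[C@]1(O)CC[C@H](O)C=C1
F4 | step 11 | (1R,4S)-4-hydroxy-4-{4,6-bis[2-(trimethylsilyl)ethoxy]pyridin-3-yl}cyclohex-2-en-1-yl 4-nitrobenzoate | C[Si](C)(C)CCOc1cc(OCC[Si](C)(C)C)c(cn1)[C@]1(O)CC[C@@H](OC(=O)c2ccc(cc2)[N+](=O)[O-])C=C1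
F5 | step 11 | (1S,4R)-1-{4,6-bis[2-(trimethylsilyl)ethoxy]pyridin-3-yl}cyclohex-2-ene-1,4-diol | C[Si](C)(C)CCOc1cc(OCC[Si](C)(C)C)c(cn1)[C@]1(O)CC[C@@H](O)C=C1
F6 | step 11 | (1S,4R)-4-[(tert-butyldimethylsilyl)oxy]-1-{4,6-bis[2-(trimethylsilyl)ethoxy]pyridin-3-yl}cyclohex-2-en-1-ol | C[Si](C)(C)CCOc1cc(OCC[Si](C)(C)C)c(cn1)[C@]1(O)CC[C@@H](O[Si](C)(C)C(C)(C)C)C=C1
F7 | step 15 | (2E,4E,8S,10E,12E)-4,8-dimethyltetradeca-2,4,10,12-tetraenal | C/C=C/C=C/C[C@@H](C)CC/C=C(C)/C=C/C=O
F8 | step 15 | (1R,2R,4aS,7S,8aR)-4,7-dimethyl-1-[(E)-prop-1-enyl]-1,2,4a,5,6,7,8,8a-octahydronaphthalene-2-carbaldehyde | C/C=C/[C@@H]1[C@H]2C[C@@H](C)CC[C@@H]2C(C)=C[C@@H]1C=O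
F9 | step 15 | (1R,2S,4aS,7S,8aR)-4,7-dimethyl-1-[(E)-prop-1-enyl]-1,2,4a,5,6,7,8,8a-octahydronaphthalene-2-carbaldehyde | C/C=C/[C@@H]1[C@H]2C[C@@H](C)CC[C@@H]2C(C)=C[C@H]1C=O
F10 | step 15 | secondary carbinol from 22 and F9 (mixture at the carbinol carbon) | C/C=C/[C@@H]1[C@H]2C[C@@H](C)CC[C@@H]2C(C)=C[C@H]1C(O)c1c(OCC[Si](C)(C)C)c(cnc1OCC[Si](C)(C)C)[C@]1(O[Si](CC)(CC)CC)CC[C@@H](O[Si](C)(C)C(C)(C)C)[C@@H]2O[C@@H]21
F11 | step 12 | 5-{(1S,2R,5R,6R)-5-[(tert-butyldimethylsilyl)oxy]-2-[(triethylsilyl)oxy]-7-oxabicyclo[4.1.0]heptan-2-yl}-2,4-bis[2-(trimethylsilyl)ethoxy]pyridine 1-oxide | C[Si](C)(C)CCOc1cc(OCC[Si](C)(C)C)c(c[n+]1[O-])[C@]1(O[Si](CC)(CC)CC)CC[C@@H](O[Si](C)(C)C(C)(C)C)[C@@H]2O[C@@H]21
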